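**Plan**
Retrosynthesis first masks the N–OH as an O-tetrahydropyranyl acetal, then cuts three bonds of the 1H-pyrrole-2,5-dione ring together: C3–C2(=O), C4–C5(=O) and N1–C5.
This is possible because the ring is a formal (2+2+1) adduct: C3=C4 with its benzyl and aryl groups is an internal alkyne, N1–C2(=O) with its N–O bond is an O-isocyanate, and C5=O is carbon monoxide. N1 lies between two like carbonyl carbons, so either orientation of the unsymmetrical alkyne gives the same ring.
Further cuts: the aryl–C(sp) bond of the alkyne (Sonogashira) and the aryl O–CH2 bond of the prenyl ether (Williamson).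
Forward: prenylation of 4-iodophenol, coupling with 3-phenylprop-1-yne, ruthenium-catalysed assembly of the only ring to be built (from the alkyne, CO and an O-isocyanate released in the flask from a phenyl carbamate), then acetal cleavage.
Stereochemistry: the target has no stereocentre; the cis arrangement of the two carbonyl groups on C3=C4 is fixed by the ring.

Key step: step 4

Remark: all compounds that carry the tetrahydropyranyl group are racemic at the acetal carbon, which is lost in the last step.

**Step 1**
Reactants: 1 4-iodophenol; 2 1-bromo-3-methylbut-2-ene (prenyl bromide)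
Product: 3 1-iodo-4-[(3-methylbut-2-en-1-yl)oxy]benzene
Conditions: K2CO3, acetone, reflux
Reagents that add atoms: none
Why: Williamson ether synthesis, in which the phenoxide of 1 displaces bromide from the primary allylic bromide 2 by SN2, O-alkylation being favoured with a carbonate base in a polar aprotic solvent.

**Step 2**
Reactants: 3 1-iodo-4-[(3-methylbut-2-en-1-yl)oxy]benzene; 4 prop-2-yn-1-ylbenzene (3-phenylprop-1-yne)
Product: 5 1-[(3-methylbut-2-en-1-yl)oxy]-4-(3-phenylprop-1-yn-1-yl)benzene
Conditions: PdCl2(PPh3)2 (2 mol%), CuI (4 mol%), Et3N, THF, room temperature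
Reagents that add atoms: none
Why: Sonogashira coupling of an aryl iodide with a terminal alkyne runs at room temperature, where the mild amine base should not isomerise the 1,3-diarylpropyne to the allene.

**Step 3**
Reactants: 6 O-(tetrahydro-2H-pyran-2-yl)hydroxylamine (racemic); 7 phenyl chloroformate
Product: 8 phenyl N-(tetrahydro-2H-pyran-2-yloxy)carbamate (racemic)
Conditions: pyridine, CH2Cl2, 0 °C to room temperature
Reagents that add atoms: none
Why: N-acylation of an O-alkylhydroxylamine by a chloroformate (carbamate formation) is routine, nitrogen being the only nucleophilic site, and it gives a bench-stable blocked form of the O-isocyanate.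

**Step 4**
Reactants: 5 1-[(3-methylbut-2-en-1-yl)oxy]-4-(3-phenylprop-1-yn-1-yl)benzene; 8 phenyl N-(tetrahydro-2H-pyran-2-yloxy)carbamate
Product: 10 3-benzyl-4-{4-[(3-methylbut-2-en-1-yl)oxy]phenyl}-1-(tetrahydro-2H-pyran-2-yloxy)-1H-pyrrole-2,5-dione (racemic), via 2-(isocyanatooxy)tetrahydro-2H-pyran 9 (not isolated)
Conditions: Ru3(CO)12 (5 mol%), CO (1 atm), mesitylene, 130 °C, 8 (2 equiv) added slowly by syringe pump, no added base
Reagents that add atoms: carbon monoxide, [C-]#[O+]
Why: Proposed new method: thermal loss of phenol from 8 should release the O-isocyanate 9 at a low stationary concentration, zerovalent ruthenium carbonyl should couple its N=C bond oxidatively with the alkyne of 5 to a five-membered aza-ruthenacycle, and CO insertion followed by reductive elimination should release the imide and return the zerovalent metal. The closest known reaction type is the Ru3(CO)12-catalysed intermolecular (2+2+1) cocyclisation of aryl or alkyl isocyanates, internal alkynes and CO to maleimides, combined with the known release of O-isocyanates from phenyl N-alkoxycarbamates; new is the N-alkoxy isocyanate as the two-atom partner. The one ring formed, the 1H-pyrrole-2,5-dione, closes in the (2+2+1) mode from the two alkyne carbons, N=C of 9 and one CO, its last bond arising by reductive elimination from a six-membered metallacycle, and the bond from the aryl-bearing olefinic carbon to its carbonyl carbon is made here. No stereocentre is created, and the cis relation of the two carbonyl carbons across C3=C4 follows from syn addition to the alkyne on the metal. Regioselectivity is not needed, since N1 lies between two like carbonyl groups and both orientations of the unsymmetrical alkyne converge on 10. The chemoselectivity needed, cocyclisation ahead of isocyanate trimerisation, alkyne homocoupling and N–O insertion, is sought through slow addition of 8, the CO atmosphere and the low homocoupling tendency of a hindered internal alkyne.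

**Step 5**
Reactants: 10 3-benzyl-4-{4-[(3-methylbut-2-en-1-yl)oxy]phenyl}-1-(tetrahydro-2H-pyran-2-yloxy)-1H-pyrrole-2,5-dione
Product: 11 himanimide C, 3-benzyl-1-hydroxy-4-{4-[(3-methylbut-2-en-1-yl)oxy]phenyl}-1H-pyrrole-2,5-dione
Conditions: pyridinium p-toluenesulfonate (10 mol%), MeOH, 40 °C
Reagents that add atoms: none
Why: Acid-catalysed transacetalisation (tetrahydropyranyl ether cleavage) with methanol is fast for the acetal of an acidic N-hydroxyimide and mild enough to leave the aryl prenyl ether and the ring alkene untouched.

**Compound list**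
1 | 4-iodophenol | Oc1ccc(I)cc1 | starting material
2 | 1-bromo-3-methylbut-2-ene (prenyl bromide) | CC(C)=CCBr | starting material
3 | 1-iodo-4-[(3-methylbut-2-en-1-yl)oxy]benzene | CC(C)=CCOc1ccc(I)cc1 | intermediate
4 | prop-2-yn-1-ylbenzene (3-phenylprop-1-yne) | C#CCc1ccccc1 | starting material
5 | 1-[(3-methylbut-2-en-1-yl)oxy]-4-(3-phenylprop-1-yn-1-yl)benzene | CC(C)=CCOc1ccc(C#CCc2ccccc2)cc1 | intermediate
6 | O-(tetrahydro-2H-pyran-2-yl)hydroxylamine (racemic) | NOC1CCCCO1 | starting material
7 | phenyl chloroformate | O=C(Cl)Oc1ccccc1 | starting material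
8 | phenyl N-(tetrahydro-2H-pyran-2-yloxy)carbamate (racemic) | O=C(NOC1CCCCO1)Oc1ccccc1 | intermediate
9 | 2-(isocyanatooxy)tetrahydro-2H-pyran (racemic, not isolated) | O=C=NOC1CCCCO1 | intermediate
10 | 3-benzyl-4-{4-[(3-methylbut-2-en-1-yl)oxy]phenyl}-1-(tetrahydro-2H-pyran-2-yloxy)-1H-pyrrole-2,5-dione (racemic) | CC(C)=CCOc1ccc(C2=C(Cc3ccccc3)C(=O)N(OC3CCCCO3)C2=O)cc1 | intermediate
11 | himanimide C | CC(C)=CCOc1ccc(C2=C(Cc3ccccc3)C(=O)N(O)C2=O)cc1 | target

**Step count**
Total step count: 5. Longest linear sequence: 4 steps (steps 1, 2, 4, 5); step 3 is a one-step side branch that prepares the blocked isocyanate.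

**Steps most likely to fail**

Step 4. The low-valent ruthenium may insert into the N–O bond of the O-isocyanate, the isocyanate may condense with itself faster than it is taken up by the metal, or a ruthenium hydride formed from the released phenol may shift the prenyl double bond. The fallback uses known chemistry and sets out from 5. Cocyclisation of 5 with commercial 4-methylphenyl isocyanate and CO (Ru3(CO)12, mesitylene, 130 °C), the established substrate class of this reaction, would give 3-benzyl-1-(4-methylphenyl)-4-{4-[(3-methylbut-2-en-1-yl)oxy]phenyl}-1H-pyrrole-2,5-dione F1. KOH in aqueous THF–MeOH at reflux, then acidification with dilute HCl, would open the imide and close the diacid to 3-benzyl-4-{4-[(3-methylbut-2-en-1-yl)oxy]phenyl}furan-2,5-dione F2 with loss of 4-methylaniline. Condensation of F2 with NH2OH·HCl in pyridine at 90 °C would introduce the N–OH group after the ring is made and come back to the route at 11.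

Step 2. The doubly activated propargylic CH2 may isomerise to the allene under the amine base, or the terminal alkyne may homocouple oxidatively. The fallback sets out from 3 and forms the propargylic C(sp)–C(sp3) bond instead of the aryl–C(sp) bond. Sonogashira coupling of 3 with ethynyltrimethylsilane (PdCl2(PPh3)2, CuI, Et3N) would give trimethyl({4-[(3-methylbut-2-en-1-yl)oxy]phenyl}ethynyl)silane F3. K2CO3 in MeOH would give 1-ethynyl-4-[(3-methylbut-2-en-1-yl)oxy]benzene F4. EtMgBr in THF would give bromo({4-[(3-methylbut-2-en-1-yl)oxy]phenyl}ethynyl)magnesium F5, and its CuBr-catalysed alkylation with benzyl bromide at reflux would come back to the route at 5.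

Step 5. Acid may ionise the aryl prenyl ether in competition with acetal cleavage, or methanol may add to the electron-poor ring alkene. The fallback sets out from 5 and 7 and replaces the acid-labile acetal by a fluoride-labile silyl group. O-(tert-Butyldiphenylsilyl)hydroxylamine and 7 (pyridine, CH2Cl2) would give phenyl N-[(tert-butyldiphenylsilyl)oxy]carbamate F6. Used in place of 8 under the conditions of step 4, F6 would release tert-butyl(isocyanatooxy)diphenylsilane F7 and give 3-benzyl-1-[(tert-butyldiphenylsilyl)oxy]-4-{4-[(3-methylbut-2-en-1-yl)oxy]phenyl}-1H-pyrrole-2,5-dione F8. HF·pyridine in THF at 0 °C would cleave the silyl group and come back to the route at 11.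

**Further compounds**
F1 | step 4 | 3-benzyl-1-(4-methylphenyl)-4-{4-[(3-methylbut-2-en-1-yl)oxy]phenyl}-1H-pyrrole-2,5-dione | CC(C)=CCOc1ccc(C2=C(Cc3ccccc3)C(=O)N(c3ccc(C)cc3)C2=O)cc1
F2 | step 4 | 3-benzyl-4-{4-[(3-methylbut-2-en-1-yl)oxy]phenyl}furan-2,5-dione | CC(C)=CCOc1ccc(C2=C(Cc3ccccc3)C(=O)OC2=O)cc1
F3 | step 2 | trimethyl({4-[(3-methylbut-2-en-1-yl)oxy]phenyl}ethynyl)silane | CC(C)=CCOc1ccc(C#C[Si](C)(C)C)cc1
F4 | step 2 | 1-ethynyl-4-[(3-methylbut-2-en-1-yl)oxy]benzene | CC(C)=CCOc1ccc(C#C)cc1
F5 | step 2 | bromo({4-[(3-methylbut-2-en-1-yl)oxy]phenyl}ethynyl)magnesium | CC(C)=CCOc1ccc(C#C[Mg]Br)cc1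
F6 | step 5 | phenyl N-[(tert-butyldiphenylsilyl)oxy]carbamate | CC(C)(C)[Si](ONC(=O)Oc1ccccc1)(c1ccccc1)c1ccccc1
F7 | step 5 | tert-butyl(isocyanatooxy)diphenylsilane | CC(C)(C)[Si](ON=C=O)(c1ccccc1)c1ccccc1
F8 | step 5 | 3-benzyl-1-[(tert-butyldiphenylsilyl)oxy]-4-{4-[(3-methylbut-2-en-1-yl)oxy]phenyl}-1H-pyrrole-2,5-dione | CC(C)=CCOc1ccc(C2=C(Cc3ccccc3)C(=O)N(O[Si](c3ccccc3)(c3ccccc3)C(C)(C)C)C2=O)cc1
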